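Decalin numbering: ring A = C1–C5, C10 (C4 bears the side chain); ring B = C5–C10 (C8 methine, C9 quaternary, C11 = ArCH2). Everything rests on the C9–C10 bond. A reductive Heck cyclisation closes ring B last: the C10 enol triflate of a monocyclic ring-A precursor adds 6-exo across a tethered C9=C11 styrene, which creates the C9 quaternary centre, leaves the C5=C10 alkene exactly where the triflate was, and, because palladium ends on C11 next to a carbon without hydrogen, allows formate to deliver the ArCH2 group. The precursor comes from a copper-catalysed conjugate addition/aldol union of side chain, ring A and aryl tether.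

Key step: step 12

Assumption: the aryl sulfate half-esters are written protonated, as in the target formula; in practice 31 and 32 would be handled as ammonium or sodium salts.

Abbreviations: SC = (3E,7S,8R)-7,8-bis(tert-butyldimethylsilyloxy)-4,8,12-trimethyltrideca-3,11-dien-1-yl; Ar = 2,5-dimethoxyphenyl. In monocyclic intermediates C10 is the carbonyl or enol carbon, C5 the adjacent substituted carbon, C4 the quaternary carbon, and C6–C9 and C11 are the tether carbons.

Step 1
Reactants: 1 2,5-dimethoxybenzaldehyde; 2 but-2-yne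
Product: 5 (1R,2E)-1-(2,5-dimethoxyphenyl)-2-methylbut-2-en-1-ol, via (Z)-but-2-en-2-yl(dicyclohexyl)borane 3 (not isolated), via (E)-but-2-en-2-yl(methyl)zinc 4 (not isolated)
Conditions: Cy2BH, PhMe, 0 °C to rt; Me2Zn, −78 °C; (+)-MIB (3-exo-morpholinoisoborneol, 5 mol %), then 1, −10 °C; H2O work-up
Reagents that add atoms: none
Why: Asymmetric alkenylzinc addition to an aldehyde: syn-hydroboration fixes the (E)-trisubstituted alkene, boron-to-zinc exchange gives the alkenylzinc, and the amino-alcohol zinc catalyst should deliver it to the Re face of the aldehyde to set the (R)-carbinol (the antipodal ligand is used should the sense prove opposite).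

Step 2
Reactants: 5 (1R,2E)-1-(2,5-dimethoxyphenyl)-2-methylbut-2-en-1-ol
Product: 7 (3S,4E)-5-(2,5-dimethoxyphenyl)-3,4-dimethylpent-4-enal, via allyl vinyl ether 6 (not isolated)
Conditions: butyl vinyl ether (excess), Pd(OCOCF3)2 (1 mol %), 4,7-diphenyl-1,10-phenanthroline (1 mol %), Et3N (cat.), 75 °C; then PhMe, 110 °C
Reagents that add atoms: butyl vinyl ether, C=COCCCC
Why: Transfer vinylation followed by Claisen rearrangement: the chair transition state with the aryl group pseudo-equatorial transfers the carbinol chirality suprafacially to C8 (S) and gives the (E)-styrene.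

Step 3
Reactants: 8 pent-3-yn-1-ol
Product: 9 5-bromopent-2-yne
Conditions: CBr4, PPh3, CH2Cl2, 0 °C
Reagents that add atoms: carbon tetrabromide, BrC(Br)(Br)Br
Why: Appel bromination of a primary alcohol; the internal alkyne is inert.

Step 4
Reactants: 9 5-bromopent-2-yne
Product: 11 (2E)-5-bromo-2-iodopent-2-ene, via alkenylzirconocene chloride 10 (not isolated)
Conditions: Cp2Zr(H)Cl (1.5 equiv), THF, rt to 40 °C; I2, 0 °C
Reagents that add atoms: iodine, [I][I]
Why: Hydrozirconation–iodination: syn addition places zirconium on the less hindered, methyl-bearing alkyne carbon and iodinolysis proceeds with retention, giving the (E)-2-iodoalkene; the alkyl bromide is tolerated.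

Step 5
Reactants: 12 geraniol
Product: 13 (2R,3R)-2,3-epoxygeraniol
Conditions: Ti(OiPr)4 (5 mol %), D-(−)-diethyl tartrate (7 mol %), t-BuOOH, 4 Å MS, CH2Cl2, −20 °C
Reagents that add atoms: tert-butyl hydroperoxide, CC(C)(C)OO
Why: Sharpless asymmetric epoxidation: the D-(−)-tartrate catalyst delivers oxygen to the face that gives the (2R,3R)-epoxide, and only the allylic alkene reacts.

Step 6
Reactants: 13 (2R,3R)-2,3-epoxygeraniol
Product: 15 (3S,4R)-4,8-dimethylnona-1,7-diene-3,4-diol, via terminal epoxy alcohol 14 (not isolated)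
Conditions: Me3S+ I− (5 equiv), n-BuLi (4.8 equiv), THF, −10 °C to rt
Reagents that add atoms: trimethylsulfonium iodide, C[S+](C)C.[I-]
Why: Payne rearrangement, then sulfonium-ylide opening of the terminal epoxide and elimination (one-carbon homologation to an allylic alcohol): the primary alkoxide inverts C2 to the (S)-carbinol while the tertiary C–O bond is untouched (R), which gives the anti-diol of the target.

Step 7
Reactants: 15 (3S,4R)-4,8-dimethylnona-1,7-diene-3,4-diol
Product: 16 (3S,4R)-3,4-bis(tert-butyldimethylsilyloxy)-4,8-dimethylnona-1,7-diene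
Conditions: TBSOTf (3 equiv), 2,6-lutidine, CH2Cl2, 0 °C to rt
Reagents that add atoms: tert-butyldimethylsilyl trifluoromethanesulfonate, CC(C)(C)[Si](C)(C)OS(=O)(=O)C(F)(F)F
Why: Silylation with the silyl triflate masks the secondary and the hindered tertiary hydroxyl, so that the Grignard, hydride and sulfation steps are tolerated and fluoride can release the diol at the end.

Step 8
Reactants: 16 (3S,4R)-3,4-bis(tert-butyldimethylsilyloxy)-4,8-dimethylnona-1,7-diene; 11 (2E)-5-bromo-2-iodopent-2-ene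
Product: 18 (3E,7S,8R)-1-bromo-7,8-bis(tert-butyldimethylsilyloxy)-4,8,12-trimethyltrideca-3,11-diene (SC–Br), via B-alkyl-9-borabicyclononane 17 (not isolated)
Conditions: 9-BBN (1.1 equiv), THF, 0 °C to rt; then 11, Pd(dppf)Cl2 (5 mol %), AsPh3 (10 mol %), Cs2CO3, DMF/H2O, rt
Reagents that add atoms: none
Why: Chemoselective anti-Markovnikov hydroboration of the monosubstituted alkene followed by B-alkyl Suzuki–Miyaura coupling, which joins the alkyl carbon to the alkenyl iodide with retention of the (E)-geometry and leaves the primary bromide untouched.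

Step 9
Reactants: 18 SC–Br; 19 3-methylcyclohex-2-en-1-one; 7 (3S,4E)-5-(2,5-dimethoxyphenyl)-3,4-dimethylpent-4-enal
Product: 22 aldol adduct (3R)-2-[(3S,4E)-5-Ar-1-hydroxy-3,4-dimethylpent-4-en-1-yl]-3-methyl-3-SC-cyclohexan-1-one (epimers at C5 and C6), via Grignard reagent 20 (not isolated), via magnesium enolate 21 (not isolated)
Conditions: Mg, Et2O, rt; then 19, Cu(OTf)2 (3 mol %), chiral C2-symmetric imidazolinium chloride (NHC precursor, 4 mol %, antipode giving 4R), Et2O, 0 °C; then 7, −78 °C; H2O work-up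
Reagents that add atoms: none
Why: Copper-catalysed asymmetric conjugate addition of the Grignard reagent to the β-methyl enone sets the quaternary C4 centre (R) under catalyst control, and the regiodefined magnesium enolate is trapped at C5 by aldol addition to 7; the centres formed at C5 and C6 are erased in steps 10 to 12.

Step 10
Reactants: 22 aldol adduct
Product: 24 (3R)-2-[(3S,4E)-5-Ar-3,4-dimethylpent-4-en-1-ylidene]-3-methyl-3-SC-cyclohexan-1-one, via secondary mesylate 23 (not isolated)
Conditions: MsCl, Et3N, CH2Cl2, 0 °C; then DBU, rt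
Reagents that add atoms: none
Why: Mesylation and E1cB elimination should give the exocyclic C5=C6 enone; its geometry is irrelevant because C6 becomes CH2 in the next step.

Step 11
Reactants: 24 exocyclic enone
Product: 26 (3R)-2-[(3S,4E)-5-Ar-3,4-dimethylpent-4-en-1-yl]-3-methyl-3-SC-cyclohex-1-en-1-yl trifluoromethanesulfonate, via lithium enolate 25 (not isolated)
Conditions: LiBH(s-Bu)3 (1.1 equiv), THF, −78 °C; then PhNTf2, −78 °C to rt
Reagents that add atoms: N-phenylbis(trifluoromethanesulfonimide), O=S(=O)(N(c1ccccc1)S(=O)(=O)C(F)(F)F)C(F)(F)F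
Why: Conjugate reduction by the hindered borohydride generates the enolate regiospecifically toward C5, and O-triflation traps it as the tetrasubstituted C10 enol triflate (conjugate reduction–enolate triflation).

Step 12
Reactants: 26 C10 enol triflate
Product: 28 2-{[(1R,2S,5R)-1,2,5-trimethyl-5-SC-1,2,3,4,5,6,7,8-octahydronaphthalen-1-yl]methyl}-1,4-dimethoxybenzene, via benzylic alkylpalladium formate 27 (not isolated)
Conditions: Pd(OAc)2 (10 mol %), (R)-BINAP (12 mol %), HCO2Na (2 equiv, added in portions), DMF, 80 °C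
Reagents that add atoms: none
Why: Zerovalent palladium, formed in situ from Pd(OAc)2 and the phosphine, inserts into the C10–OTf bond, the alkenylpalladium adds syn across the tethered C9=C11 styrene with C10 bonding to C9, and the benzylic C11–palladium species 27, which has no β-hydrogen because C9 is now quaternary, takes up formate, loses CO2 and reductively eliminates C11–H. The closest known reaction type is the intramolecular Heck cyclisation with hydride capture (reductive Heck), including its asymmetric variants with BINAP and enol triflates. Ring B is closed in the 6-exo-trig mode, and the C5=C10 alkene is not made by elimination but carried over from the enol triflate, so its position is unambiguous. The new C9 stereocentre is controlled by C8 in a chair-like insertion transition state in which the C9–C11 bond eclipses C10–Pd and the C8 methyl group is pseudo-equatorial, which puts the C8 and C9 methyl groups cis; because this intrinsic bias is expected to be modest for an (E)-styrene, (R)-BINAP is proposed to reinforce the same alkene face, the matched antipode to be identified by trying both. The step needs insertion to outrun formate reduction of the alkenylpalladium (portionwise addition of the sparingly soluble formate keeps hydride concentration low) and 6-exo attack on the styrene to outrun attack on the side-chain alkenes; the nearest of these, three carbons out from C4, could only give a bridged bicyclo[3.3.1] ring with a bridgehead alkene, and the others are remote.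

Step 13
Reactants: 28 dimethyl ether
Product: 30 2-{[(1R,2S,5R)-1,2,5-trimethyl-5-SC-1,2,3,4,5,6,7,8-octahydronaphthalen-1-yl]methyl}benzene-1,4-diol, via benzoquinone 29 (not isolated)
Conditions: (NH4)2Ce(NO3)6 (2.5 equiv), MeCN/H2O, 0 °C, 10 min; then aqueous Na2S2O4, EtOAc, rt
Reagents that add atoms: water, O
Why: Oxidative demethylation of the 1,4-dimethoxyarene by the tetravalent cerium salt to the quinone (carbonyl oxygen from water) and dithionite reduction to the hydroquinone avoid acid, which could cyclise a free phenol onto the C5=C10 alkene.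

Step 14
Reactants: 30 hydroquinone
Product: 31 2-{[(1R,2S,5R)-1,2,5-trimethyl-5-SC-1,2,3,4,5,6,7,8-octahydronaphthalen-1-yl]methyl}-1,4-phenylene bis(hydrogen sulfate)
Conditions: SO3·pyridine (6 equiv), pyridine, rt to 45 °C
Reagents that add atoms: sulfur trioxide–pyridine complex, O=S(=O)([O-])[n+]1ccccc1
Why: O-Sulfation of both phenols with the sulfur trioxide–amine complex; the only other hydroxyls are masked as silyl ethers.

Step 15
Reactants: 31 silyl-protected bis(hydrogen sulfate)
Product: 32 target, 2-{[(1R,2S,5R)-5-[(3E,7S,8R)-7,8-dihydroxy-4,8,12-trimethyltrideca-3,11-dien-1-yl]-1,2,5-trimethyl-1,2,3,4,5,6,7,8-octahydronaphthalen-1-yl]methyl}-1,4-phenylene bis(hydrogen sulfate)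
Conditions: Bu4NF (6 equiv), THF, rt to 45 °C; aqueous work-up, reversed-phase chromatography
Reagents that add atoms: none
Why: Fluoride-mediated desilylation should release the diol without touching the aryl sulfates, the alkenes or any stereocentre.

Compound list
1 | 2,5-dimethoxybenzaldehyde | COc1ccc(OC)c(C=O)c1 | starting material
2 | but-2-yne | CC#CC | starting material
3 | (Z)-but-2-en-2-yl(dicyclohexyl)borane | C/C=C(\C)B(C1CCCCC1)C1CCCCC1 | intermediate (not isolated)
4 | (E)-but-2-en-2-yl(methyl)zinc | C/C=C(\C)[Zn]C | intermediate (not isolated)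
5 | (1R,2E)-1-(2,5-dimethoxyphenyl)-2-methylbut-2-en-1-ol | C/C=C(\C)[C@@H](O)c1cc(OC)ccc1OC | intermediate
6 | 2-[(1R,2E)-1-(ethenyloxy)-2-methylbut-2-en-1-yl]-1,4-dimethoxybenzene | C/C=C(\C)[C@@H](OC=C)c1cc(OC)ccc1OC | intermediate (not isolated)
7 | (3S,4E)-5-(2,5-dimethoxyphenyl)-3,4-dimethylpent-4-enal | O=CC[C@H](C)/C(C)=C/c1cc(OC)ccc1OC | intermediate
8 | pent-3-yn-1-ol | CC#CCCO | starting material
9 | 5-bromopent-2-yne | CC#CCCBr | intermediate
10 | chlorobis(cyclopentadienyl)[(2E)-5-bromopent-2-en-2-yl]zirconium | C/C(=C\CCBr)[Zr](Cl)(C1C=CC=C1)C1C=CC=C1 | intermediate (not isolated)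
11 | (2E)-5-bromo-2-iodopent-2-ene | C/C(I)=C\CCBr | intermediate
12 | geraniol, (2E)-3,7-dimethylocta-2,6-dien-1-ol | CC(C)=CCC/C(C)=C/CO | starting material
13 | (2R,3R)-2,3-epoxygeraniol | CC(C)=CCC[C@@]1(C)O[C@@H]1CO | intermediate
14 | (2R)-6-methyl-2-[(2S)-oxiran-2-yl]hept-5-en-2-ol | CC(C)=CCC[C@@](C)(O)[C@@H]1CO1 | intermediate (not isolated)
15 | (3S,4R)-4,8-dimethylnona-1,7-diene-3,4-diol | CC(C)=CCC[C@@](C)(O)[C@@H](O)C=C | intermediate
16 | (3S,4R)-3,4-bis(tert-butyldimethylsilyloxy)-4,8-dimethylnona-1,7-diene | CC(C)=CCC[C@@](C)(O[Si](C)(C)C(C)(C)C)[C@@H](O[Si](C)(C)C(C)(C)C)C=C | intermediate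
17 | 9-[(3S,4R)-3,4-bis(tert-butyldimethylsilyloxy)-4,8-dimethylnon-7-en-1-yl]-9-borabicyclo[3.3.1]nonane | CC(C)=CCC[C@@](C)(O[Si](C)(C)C(C)(C)C)[C@@H](O[Si](C)(C)C(C)(C)C)CCB1C2CCCC1CCC2 | intermediate (not isolated)
18 | (3E,7S,8R)-1-bromo-7,8-bis(tert-butyldimethylsilyloxy)-4,8,12-trimethyltrideca-3,11-diene (SC–Br) | CC(C)=CCC[C@@](C)(O[Si](C)(C)C(C)(C)C)[C@@H](O[Si](C)(C)C(C)(C)C)CC/C(C)=C/CCBr | intermediate
19 | 3-methylcyclohex-2-en-1-one | CC1=CC(=O)CCC1 | starting material
20 | SC–MgBr, Grignard reagent of 18 | CC(C)=CCC[C@@](C)(O[Si](C)(C)C(C)(C)C)[C@@H](O[Si](C)(C)C(C)(C)C)CC/C(C)=C/CC[Mg]Br | intermediate (not isolated)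
21 | bromomagnesium (3R)-3-methyl-3-SC-cyclohex-1-en-1-olate | CC(C)=CCC[C@@](C)(O[Si](C)(C)C(C)(C)C)[C@@H](O[Si](C)(C)C(C)(C)C)CC/C(C)=C/CC[C@@]1(C)CCCC(O[Mg]Br)=C1 | intermediate (not isolated)
22 | (3R)-2-[(3S,4E)-5-Ar-1-hydroxy-3,4-dimethylpent-4-en-1-yl]-3-methyl-3-SC-cyclohexan-1-one, epimers at C5 and C6 | CC(C)=CCC[C@@](C)(O[Si](C)(C)C(C)(C)C)[C@@H](O[Si](C)(C)C(C)(C)C)CC/C(C)=C/CC[C@@]1(C)CCCC(=O)C1C(O)C[C@H](C)/C(C)=C/c1cc(OC)ccc1OC | intermediate
23 | methanesulfonate of 22 at the C6 hydroxyl | CC(C)=CCC[C@@](C)(O[Si](C)(C)C(C)(C)C)[C@@H](O[Si](C)(C)C(C)(C)C)CC/C(C)=C/CC[C@@]1(C)CCCC(=O)C1C(OS(C)(=O)=O)C[C@H](C)/C(C)=C/c1cc(OC)ccc1OC | intermediate (not isolated)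
24 | (3R)-2-[(3S,4E)-5-Ar-3,4-dimethylpent-4-en-1-ylidene]-3-methyl-3-SC-cyclohexan-1-one, C5=C6 geometry not defined | CC(C)=CCC[C@@](C)(O[Si](C)(C)C(C)(C)C)[C@@H](O[Si](C)(C)C(C)(C)C)CC/C(C)=C/CC[C@@]1(C)CCCC(=O)C1=CC[C@H](C)/C(C)=C/c1cc(OC)ccc1OC | intermediate
25 | lithium (3R)-2-[(3S,4E)-5-Ar-3,4-dimethylpent-4-en-1-yl]-3-methyl-3-SC-cyclohex-1-en-1-olate | CC(C)=CCC[C@@](C)(O[Si](C)(C)C(C)(C)C)[C@@H](O[Si](C)(C)C(C)(C)C)CC/C(C)=C/CC[C@@]1(C)CCCC(O[Li])=C1CC[C@H](C)/C(C)=C/c1cc(OC)ccc1OC | intermediate (not isolated)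
26 | (3R)-2-[(3S,4E)-5-Ar-3,4-dimethylpent-4-en-1-yl]-3-methyl-3-SC-cyclohex-1-en-1-yl trifluoromethanesulfonate | CC(C)=CCC[C@@](C)(O[Si](C)(C)C(C)(C)C)[C@@H](O[Si](C)(C)C(C)(C)C)CC/C(C)=C/CC[C@@]1(C)CCCC(OS(=O)(=O)C(F)(F)F)=C1CC[C@H](C)/C(C)=C/c1cc(OC)ccc1OC | intermediate
27 | cyclised benzylic palladium formate (phosphine omitted; the palladium-bearing C11 is fixed by syn addition and then erased) | CC(C)=CCC[C@@](C)(O[Si](C)(C)C(C)(C)C)[C@@H](O[Si](C)(C)C(C)(C)C)CC/C(C)=C/CC[C@@]1(C)CCCC2=C1CC[C@H](C)[C@@]2(C)C([Pd]OC=O)c1cc(OC)ccc1OC | intermediate (not isolated)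
28 | 2-{[(1R,2S,5R)-1,2,5-trimethyl-5-SC-1,2,3,4,5,6,7,8-octahydronaphthalen-1-yl]methyl}-1,4-dimethoxybenzene | CC(C)=CCC[C@@](C)(O[Si](C)(C)C(C)(C)C)[C@@H](O[Si](C)(C)C(C)(C)C)CC/C(C)=C/CC[C@@]1(C)CCCC2=C1CC[C@H](C)[C@@]2(C)Cc1cc(OC)ccc1OC | intermediate
29 | 2-{[(1R,2S,5R)-1,2,5-trimethyl-5-SC-1,2,3,4,5,6,7,8-octahydronaphthalen-1-yl]methyl}cyclohexa-2,5-diene-1,4-dione | CC(C)=CCC[C@@](C)(O[Si](C)(C)C(C)(C)C)[C@@H](O[Si](C)(C)C(C)(C)C)CC/C(C)=C/CC[C@@]1(C)CCCC2=C1CC[C@H](C)[C@@]2(C)CC1=CC(=O)C=CC1=O | intermediate (not isolated)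
30 | 2-{[(1R,2S,5R)-1,2,5-trimethyl-5-SC-1,2,3,4,5,6,7,8-octahydronaphthalen-1-yl]methyl}benzene-1,4-diol | CC(C)=CCC[C@@](C)(O[Si](C)(C)C(C)(C)C)[C@@H](O[Si](C)(C)C(C)(C)C)CC/C(C)=C/CC[C@@]1(C)CCCC2=C1CC[C@H](C)[C@@]2(C)Cc1cc(O)ccc1O | intermediate
31 | 2-{[(1R,2S,5R)-1,2,5-trimethyl-5-SC-1,2,3,4,5,6,7,8-octahydronaphthalen-1-yl]methyl}-1,4-phenylene bis(hydrogen sulfate) | CC(C)=CCC[C@@](C)(O[Si](C)(C)C(C)(C)C)[C@@H](O[Si](C)(C)C(C)(C)C)CC/C(C)=C/CC[C@@]1(C)CCCC2=C1CC[C@H](C)[C@@]2(C)Cc1cc(OS(=O)(=O)O)ccc1OS(=O)(=O)O | intermediate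
32 | 2-{[(1R,2S,5R)-5-[(3E,7S,8R)-7,8-dihydroxy-4,8,12-trimethyltrideca-3,11-dien-1-yl]-1,2,5-trimethyl-1,2,3,4,5,6,7,8-octahydronaphthalen-1-yl]methyl}-1,4-phenylene bis(hydrogen sulfate) | CC(C)=CCC[C@@](C)(O)[C@@H](O)CC/C(C)=C/CC[C@@]1(C)CCCC2=C1CC[C@H](C)[C@@]2(C)Cc1cc(OS(=O)(=O)O)ccc1OS(=O)(=O)O | target

Total step count: 15. Longest linear sequence: 11 steps (steps 5 to 15, from geraniol).

Steps most likely to fail

Step 12. The migratory insertion may show poor facial discrimination at C9, since C8 biases an (E)-styrene only weakly and the ligand may be mismatched, and hydride may capture the alkenylpalladium before it cyclises. The fallback replaces the palladium chemistry by a radical ring closure and sets out from enone 24. Conjugate reduction with LiBH(s-Bu)3 and protonation of the enolate would give the saturated C10 ketone F1. SmI2 with HMPA and t-BuOH in THF would then effect a 6-exo ketyl–olefin cyclisation onto the styrene, the benzylic radical being reduced and protonated, to give the tertiary C10 alcohol F2. Dehydration with SOCl2 in pyridine toward the more substituted C5 would come back to 28.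

Step 9. Enantiofacial control may erode with so large a functionalised Grignard reagent, 1,2-addition may compete, and the hindered enolate may take a proton from the aldehyde instead of adding to it. The fallback exchanges the roles of the two carbon groups at C4 and sets out from bromide 18. Its Grignard reagent 20 would be added to 3-ethoxycyclohex-2-en-1-one with acidic work-up to give the 3-substituted cyclohexenone F3. Conjugate addition of Me3Al, catalysed by Cu(OAc)2 and a chiral phosphoramidite, with acetic anhydride quench would give the (R)-configured enol acetate F4. MeLi would release the lithium enolate, and its aldol addition to 7 comes back to 22.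

Step 6. The Payne equilibrium lies on the side of the starting epoxy alcohol, because the rearranged alkoxide is tertiary, so ylide attack may be slow or may go to the trisubstituted epoxide. The fallback builds the diol by hydrolytic opening and sets out from geraniol 12. Epoxidation with the L-(+)-tartrate catalyst would give the (2S,3S)-epoxide F5. HClO4 in aqueous THF would open it with inversion at the tertiary carbon to the (2S,3R)-triol F6. Selective tosylation of the primary hydroxyl would give the tosylate F7, and K2CO3 in MeOH would close the terminal epoxide 14, now isolated. Homologation of 14 with the same sulfonium ylide comes back to 15.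

Further compounds
F1 | step 12 | (3R)-2-[(3S,4E)-5-Ar-3,4-dimethylpent-4-en-1-yl]-3-methyl-3-SC-cyclohexan-1-one, C5 epimers | CC(C)=CCC[C@@](C)(O[Si](C)(C)C(C)(C)C)[C@@H](O[Si](C)(C)C(C)(C)C)CC/C(C)=C/CC[C@@]1(C)CCCC(=O)C1CC[C@H](C)/C(C)=C/c1cc(OC)ccc1OC
F2 | step 12 | (1R,2S,5R)-1-(2,5-dimethoxybenzyl)-1,2,5-trimethyl-5-SC-decahydronaphthalen-8a-ol, C5 and C10 not defined | CC(C)=CCC[C@@](C)(O[Si](C)(C)C(C)(C)C)[C@@H](O[Si](C)(C)C(C)(C)C)CC/C(C)=C/CC[C@@]1(C)CCCC2(O)C1CC[C@H](C)[C@@]2(C)Cc1cc(OC)ccc1OC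
F3 | step 9 | 3-SC-cyclohex-2-en-1-one | CC(C)=CCC[C@@](C)(O[Si](C)(C)C(C)(C)C)[C@@H](O[Si](C)(C)C(C)(C)C)CC/C(C)=C/CCC1=CC(=O)CCC1
F4 | step 9 | (3R)-3-methyl-3-SC-cyclohex-1-en-1-yl acetate | CC(C)=CCC[C@@](C)(O[Si](C)(C)C(C)(C)C)[C@@H](O[Si](C)(C)C(C)(C)C)CC/C(C)=C/CC[C@@]1(C)CCCC(OC(C)=O)=C1
F5 | step 6 | (2S,3S)-2,3-epoxygeraniol | CC(C)=CCC[C@]1(C)O[C@H]1CO
F6 | step 6 | (2S,3R)-3,7-dimethyloct-6-ene-1,2,3-triol | CC(C)=CCC[C@@](C)(O)[C@@H](O)CO
F7 | step 6 | (2S,3R)-2,3-dihydroxy-3,7-dimethyloct-6-en-1-yl 4-methylbenzenesulfonate | CC(C)=CCC[C@@](C)(O)[C@@H](O)COS(=O)(=O)c1ccc(C)cc1
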